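**Plan**

1. Retrosynthetic cuts, in order: the C7–C(=O) aryl ketone bond (chalcone arm off a 7-bromo-2,3-dihydrobenzofuran), the C2–C3 bond of the dihydrofuran ring, then the ArO–CH2 ether bond and the aryl–CHO bond of a benzaldehyde.
2. Enabling feature: C2 of the dihydrofuran ring bears one H, the ring oxygen O1 and the carbinol carbon of the 2-hydroxypropan-2-yl group. It is therefore the former O–CH2 of an aryl 2-hydroxy-2-methylpropyl ether, with its two C–H bonds 1,5 to the benzylic carbon C3, where a carbene can be raised from an aldehyde tosylhydrazone.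
3. Forward: 2-bromo-5-methoxyphenol is formylated between OH and OMe, etherified with 2,2-dimethyloxirane, silylated and converted into the tosylhydrazone. Carbene C–H insertion then closes the dihydrofuran, the only ring built.
4. The chalcone arm is joined last by bromine–lithium exchange at C7 and acylation with a silyl-protected 4-hydroxycinnamoyl Weinreb amide; fluoride then removes both silyl groups.
5. Stereochemistry: the single stereocentre C2 (R) is set in the insertion, where the chiral dirhodium catalyst chooses between the two enantiotopic C2–H bonds. The E-olefin comes with 4-hydroxycinnamic acid.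

Key step: step 5

Assumption: the sense of induction of dirhodium tetrakis[(1-adamantyl)(N-phthalimido)acetate], Rh2(PTAD)4, on this substrate cannot be predicted with certainty; the enantiomer of the complex that favours the (R)-product is to be used, and a trial run settles the choice.

**Route**

Step 1
Reactants: 1 2-bromo-5-methoxyphenol
Product: 2 3-bromo-2-hydroxy-6-methoxybenzaldehyde
Conditions: MgCl2, Et3N, (CH2O)n, MeCN, reflux; then aq. HCl
Reagents that add atoms: paraformaldehyde (as formaldehyde), C=O
Why: Magnesium-mediated ortho-formylation (Casiraghi–Skattebøl) delivers formaldehyde from the chelated magnesium phenoxide only to a carbon ortho to the phenol oxygen, and because the other ortho carbon carries bromine the formyl group must enter between OH and OMe, a position that is known to react in 3-alkoxyphenols.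

Step 2
Reactants: 2 3-bromo-2-hydroxy-6-methoxybenzaldehyde; 3 2,2-dimethyloxirane
Product: 4 3-bromo-2-(2-hydroxy-2-methylpropoxy)-6-methoxybenzaldehyde
Conditions: 3 (3 equiv), K2CO3 (0.5 equiv), DMF, 90 °C, sealed tube
Reagents that add atoms: none
Why: Base-mediated epoxide opening by a phenoxide (SN2 at the unsubstituted CH2 of the oxirane) installs the complete 2-hydroxy-2-methylpropyl ether in one operation, the non-enolisable aldehyde being inert to carbonate.

Step 3
Reactants: 4 3-bromo-2-(2-hydroxy-2-methylpropoxy)-6-methoxybenzaldehyde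
Product: 5 3-bromo-6-methoxy-2-[2-methyl-2-(triethylsilyloxy)propoxy]benzaldehyde
Conditions: TESOTf, 2,6-lutidine, CH2Cl2, 0 °C
Reagents that add atoms: triethylsilyl trifluoromethanesulfonate, CC[Si](CC)(CC)OS(=O)(=O)C(F)(F)F
Why: Silylation of a tertiary alcohol with a silyl triflate and a hindered pyridine base is routine and masks the hydroxyl that would otherwise trap the carbene by O–H insertion and later quench the aryllithium.

Step 4
Reactants: 5 3-bromo-6-methoxy-2-[2-methyl-2-(triethylsilyloxy)propoxy]benzaldehyde; 6 4-methylbenzenesulfonohydrazide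
Product: 7 (E)-N'-{3-bromo-6-methoxy-2-[2-methyl-2-(triethylsilyloxy)propoxy]benzylidene}-4-methylbenzenesulfonohydrazide
Conditions: THF, 4 Å MS, 40 °C
Reagents that add atoms: none
Why: Condensation of an aromatic aldehyde with a sulfonyl hydrazide gives the E-tosylhydrazone under neutral conditions that leave the triethylsilyl ether untouched.

Step 5
Reactants: 7 (E)-N'-{3-bromo-6-methoxy-2-[2-methyl-2-(triethylsilyloxy)propoxy]benzylidene}-4-methylbenzenesulfonohydrazide
Product: 10 {[2-((2R)-7-bromo-4-methoxy-2,3-dihydro-1-benzofuran-2-yl)propan-2-yl]oxy}triethylsilane, via hydrazone sodium salt 8 (not isolated), via aryldiazomethane 9 (not isolated)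
Conditions: NaH, THF, 0 °C; evaporate; Rh2(PTAD)4 (2 mol %, the antipode that gives 2R), BnEt3NCl (10 mol %), PhCF3, 40 °C
Reagents that add atoms: none
Why: Proposed new method: the deprotonated hydrazone 8 loses p-toluenesulfinate on gentle warming (Bamford–Stevens) and so feeds aryldiazomethane 9 slowly to the dirhodium tetracarboxylate (divalent rhodium), which expels N2 to give an electrophilic aryl/H rhodium carbene at the future C3; this carbene should insert into a C–H bond of the neighbouring O–CH2 group through a concerted, hydride-transfer-like three-centre transition state. The closest known reaction type is the Rh2(PTAD)4-catalysed enantioselective intramolecular insertion of diaryl carbenes into ether α-C–H bonds giving 2,3-dihydrobenzofurans, together with rhodium and ruthenium-porphyrin carbene transfer from tosylhydrazone salts; what is untested is the aldehyde-derived aryl/H carbene and a methylene flanked by a fully substituted carbon. The dihydrofuran closes by 1,5-insertion, the atoms C3, C3a, C7a, O1 and C2 forming the five-membered ring as the C2–C3 bond is made. C2 becomes stereogenic because the chiral carboxylate pocket should let only one of the two enantiotopic C2–H bonds reach the carbene, and insertion proceeds with retention at that carbon. The step needs site selectivity over the methoxy C–H bonds, which are also 1,5 to the carbene, and chemoselectivity over azine or stilbene formation: the secondary oxygen-activated C–H is the more hydridic, the bromine ortho to the ether oxygen pushes the O–CH2 group out of the ring plane toward the carbene while the methoxy methyl can lie in plane turned toward the free C5–H, and the two ortho substituents together with slow diazo release disfavour bimolecular carbene coupling.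

Step 6
Reactants: 11 (E)-4-hydroxycinnamic acid
Product: 12 (E)-3-(4-hydroxyphenyl)-N-methoxy-N-methylprop-2-enamide
Conditions: MeNHOMe·HCl, EDC·HCl, HOBt, i-Pr2NEt, DMF, 0 °C → rt
Reagents that add atoms: N,O-dimethylhydroxylamine hydrochloride, CNOC.Cl
Why: Carbodiimide/HOBt amide coupling forms the Weinreb amide chemoselectively at the carboxylic acid because the amine is far more nucleophilic than the free phenol, and the E-olefin is carried through unchanged.

Step 7
Reactants: 12 (E)-3-(4-hydroxyphenyl)-N-methoxy-N-methylprop-2-enamide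
Product: 13 (E)-3-[4-(tert-butyldimethylsilyloxy)phenyl]-N-methoxy-N-methylprop-2-enamide
Conditions: TBSCl, imidazole, DMF, rt
Reagents that add atoms: tert-butyldimethylsilyl chloride, CC(C)(C)[Si](C)(C)Cl
Why: Standard silylation of a phenol with a silyl chloride and imidazole masks the acidic OH that would otherwise consume the aryllithium in the next step.

Step 8
Reactants: 10 {[2-((2R)-7-bromo-4-methoxy-2,3-dihydro-1-benzofuran-2-yl)propan-2-yl]oxy}triethylsilane; 13 (E)-3-[4-(tert-butyldimethylsilyloxy)phenyl]-N-methoxy-N-methylprop-2-enamide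
Product: 15 (E)-3-[4-(tert-butyldimethylsilyloxy)phenyl]-1-{(2R)-4-methoxy-2-[2-(triethylsilyloxy)propan-2-yl]-2,3-dihydro-1-benzofuran-7-yl}prop-2-en-1-one, via aryllithium 14 (not isolated)
Conditions: t-BuLi (2 equiv), THF, −78 °C; then 13, −78 → −40 °C; cold aq. NH4Cl
Reagents that add atoms: none
Why: Bromine–lithium exchange gives an aryllithium stabilised by the neighbouring ring oxygen, which adds 1,2 to the Weinreb amide to form a chelated tetrahedral adduct that releases the enone only on work-up (Weinreb ketone synthesis), so over-addition is avoided and neither the E-olefin nor the C2 stereocentre is touched.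

Step 9
Reactants: 15 (E)-3-[4-(tert-butyldimethylsilyloxy)phenyl]-1-{(2R)-4-methoxy-2-[2-(triethylsilyloxy)propan-2-yl]-2,3-dihydro-1-benzofuran-7-yl}prop-2-en-1-one
Product: 16 (E)-1-[(2R)-2-(2-hydroxypropan-2-yl)-4-methoxy-2,3-dihydro-1-benzofuran-7-yl]-3-(4-hydroxyphenyl)prop-2-en-1-one
Conditions: TBAF, THF, 0 °C → rt; H2O work-up
Reagents that add atoms: none
Why: Fluoride-induced desilylation cleaves the aryl silyl ether and the tertiary triethylsilyl ether in one operation, and the chalcone has no free ortho-hydroxyl that could cyclise to a flavanone under the mildly basic conditions.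

**Compound list**

1 | 2-bromo-5-methoxyphenol | COc1ccc(Br)c(O)c1 | starting material
2 | 3-bromo-2-hydroxy-6-methoxybenzaldehyde | COc1ccc(Br)c(O)c1C=O | intermediate
3 | 2,2-dimethyloxirane | CC1(C)CO1 | starting material
4 | 3-bromo-2-(2-hydroxy-2-methylpropoxy)-6-methoxybenzaldehyde | COc1ccc(Br)c(OCC(C)(C)O)c1C=O | intermediate
5 | 3-bromo-6-methoxy-2-[2-methyl-2-(triethylsilyloxy)propoxy]benzaldehyde | COc1ccc(Br)c(OCC(C)(C)O[Si](CC)(CC)CC)c1C=O | intermediate
6 | 4-methylbenzenesulfonohydrazide (p-toluenesulfonyl hydrazide) | Cc1ccc(S(=O)(=O)NN)cc1 | starting material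
7 | (E)-N'-{3-bromo-6-methoxy-2-[2-methyl-2-(triethylsilyloxy)propoxy]benzylidene}-4-methylbenzenesulfonohydrazide | COc1ccc(Br)c(OCC(C)(C)O[Si](CC)(CC)CC)c1/C=N/NS(=O)(=O)c1ccc(C)cc1 | intermediate
8 | sodium salt of tosylhydrazone 7 | COc1ccc(Br)c(OCC(C)(C)O[Si](CC)(CC)CC)c1/C=N/[N-]S(=O)(=O)c1ccc(C)cc1.[Na+] | intermediate
9 | 1-bromo-3-(diazomethyl)-4-methoxy-2-[2-methyl-2-(triethylsilyloxy)propoxy]benzene | COc1ccc(Br)c(OCC(C)(C)O[Si](CC)(CC)CC)c1C=[N+]=[N-] | intermediate
10 | {[2-((2R)-7-bromo-4-methoxy-2,3-dihydro-1-benzofuran-2-yl)propan-2-yl]oxy}triethylsilane | COc1ccc(Br)c2c1C[C@H](C(C)(C)O[Si](CC)(CC)CC)O2 | intermediate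
11 | (E)-4-hydroxycinnamic acid | OC(=O)/C=C/c1ccc(O)cc1 | starting material
12 | (E)-3-(4-hydroxyphenyl)-N-methoxy-N-methylprop-2-enamide | CON(C)C(=O)/C=C/c1ccc(O)cc1 | intermediate
13 | (E)-3-[4-(tert-butyldimethylsilyloxy)phenyl]-N-methoxy-N-methylprop-2-enamide | CON(C)C(=O)/C=C/c1ccc(O[Si](C)(C)C(C)(C)C)cc1 | intermediate
14 | {(2R)-4-methoxy-2-[2-(triethylsilyloxy)propan-2-yl]-2,3-dihydro-1-benzofuran-7-yl}lithium | COc1ccc([Li])c2c1C[C@H](C(C)(C)O[Si](CC)(CC)CC)O2 | intermediate
15 | (E)-3-[4-(tert-butyldimethylsilyloxy)phenyl]-1-{(2R)-4-methoxy-2-[2-(triethylsilyloxy)propan-2-yl]-2,3-dihydro-1-benzofuran-7-yl}prop-2-en-1-one | COc1ccc(C(=O)/C=C/c2ccc(O[Si](C)(C)C(C)(C)C)cc2)c2c1C[C@H](C(C)(C)O[Si](CC)(CC)CC)O2 | intermediate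
16 | (E)-1-[(2R)-2-(2-hydroxypropan-2-yl)-4-methoxy-2,3-dihydro-1-benzofuran-7-yl]-3-(4-hydroxyphenyl)prop-2-en-1-one | COc1ccc(C(=O)/C=C/c2ccc(O)cc2)c2c1C[C@H](C(C)(C)O)O2 | target

**Count and risks**

Total steps: 9. Longest linear sequence: 7 (steps 1–5, 8, 9); steps 6 and 7 form the side branch.

Steps most likely to fail:

1. Step 5 (proposed new method). Three processes may spoil it:
   - insertion into the methoxy C–H instead of the hindered methylene;
   - bimolecular carbene coupling outrunning the intramolecular insertion;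
   - weak discrimination between the two enantiotopic hydrogens.

   Fallback with known chemistry, setting out from 1 and rejoining at 10: the stereocentre is taken from an asymmetric epoxidation and the ring is closed by C–O bond formation.
   - Phenol 1 is O-alkylated with 3-chloro-3-methylbut-1-yne (DBU, CuCl2 cat., MeCN) to 1-bromo-4-methoxy-2-[(2-methylbut-3-yn-2-yl)oxy]benzene F1.
   - Semi-hydrogenation (H2, lead-poisoned Pd/CaCO3, quinoline) gives 1-bromo-4-methoxy-2-[(2-methylbut-3-en-2-yl)oxy]benzene F2.
   - Heating in N,N-diethylaniline should deliver the prenyl group by aromatic Claisen rearrangement to the only free ortho carbon, giving 6-bromo-3-methoxy-2-(3-methylbut-2-en-1-yl)phenol F3.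
   - Silylation (TBSCl, imidazole) gives tert-butyl[6-bromo-3-methoxy-2-(3-methylbut-2-en-1-yl)phenoxy]dimethylsilane F4.
   - Shi epoxidation with the L-fructose-derived enantiomer of the ketone catalyst and KHSO5 (as the triple salt 2KHSO5·KHSO4·K2SO4, K2CO3 buffer, 0 °C) should give tert-butyl(6-bromo-2-{[(2S)-3,3-dimethyloxiran-2-yl]methyl}-3-methoxyphenoxy)dimethylsilane F5.
   - TBAF frees the phenoxide, which opens the epoxide 5-exo at the secondary carbon with inversion to (2R)-2-(7-bromo-4-methoxy-2,3-dihydro-1-benzofuran-2-yl)propan-2-ol F6.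
   - TESOTf/2,6-lutidine then gives 10.

2. Step 8. Conjugate addition of the aryllithium to the cinnamoyl acceptor, Michael addition of liberated N,O-dimethylhydroxylamine to the enone during quench, or premature protonation of the aryllithium may lower the return.

   Fallback, setting out from 10 and rejoining at 16: the enone is built by aldol condensation instead of acyl transfer.
   - Aryllithium 14 is acetylated with N-methoxy-N-methylacetamide to 1-{(2R)-4-methoxy-2-[2-(triethylsilyloxy)propan-2-yl]-2,3-dihydro-1-benzofuran-7-yl}ethan-1-one F7.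
   - Claisen–Schmidt condensation with 4-hydroxybenzaldehyde (KOH, EtOH) should give (E)-3-(4-hydroxyphenyl)-1-{(2R)-4-methoxy-2-[2-(triethylsilyloxy)propan-2-yl]-2,3-dihydro-1-benzofuran-7-yl}prop-2-en-1-one F8.
   - TBAF removes the triethylsilyl group to give 16.

3. Step 2. Epoxide opening may stall because the phenoxide is hindered on both sides, hydrogen-bonded to the aldehyde and weakly nucleophilic, while the volatile epoxide is lost or oligomerises.

   Fallback, setting out from 2 and rejoining at 4:
   - Alkylation with the far more reactive allylic halide 3-chloro-2-methylprop-1-ene (K2CO3, KI, DMF) gives 3-bromo-6-methoxy-2-[(2-methylprop-2-en-1-yl)oxy]benzaldehyde F9.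
   - Markovnikov hydration of the 1,1-disubstituted olefin (Mukaiyama hydration: Co(acac)2 cat., PhSiH3, O2, i-PrOH) gives 4.

**Further compounds**

F1 | step 5 | 1-bromo-4-methoxy-2-[(2-methylbut-3-yn-2-yl)oxy]benzene | COc1ccc(Br)c(OC(C)(C)C#C)c1
F2 | step 5 | 1-bromo-4-methoxy-2-[(2-methylbut-3-en-2-yl)oxy]benzene | COc1ccc(Br)c(OC(C)(C)C=C)c1
F3 | step 5 | 6-bromo-3-methoxy-2-(3-methylbut-2-en-1-yl)phenol | COc1ccc(Br)c(O)c1CC=C(C)C
F4 | step 5 | tert-butyl[6-bromo-3-methoxy-2-(3-methylbut-2-en-1-yl)phenoxy]dimethylsilane | COc1ccc(Br)c(O[Si](C)(C)C(C)(C)C)c1CC=C(C)C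
F5 | step 5 | tert-butyl(6-bromo-2-{[(2S)-3,3-dimethyloxiran-2-yl]methyl}-3-methoxyphenoxy)dimethylsilane | COc1ccc(Br)c(O[Si](C)(C)C(C)(C)C)c1C[C@@H]1OC1(C)C
F6 | step 5 | (2R)-2-(7-bromo-4-methoxy-2,3-dihydro-1-benzofuran-2-yl)propan-2-ol | COc1ccc(Br)c2c1C[C@H](C(C)(C)O)O2
F7 | step 8 | 1-{(2R)-4-methoxy-2-[2-(triethylsilyloxy)propan-2-yl]-2,3-dihydro-1-benzofuran-7-yl}ethan-1-one | COc1ccc(C(C)=O)c2c1C[C@H](C(C)(C)O[Si](CC)(CC)CC)O2
F8 | step 8 | (E)-3-(4-hydroxyphenyl)-1-{(2R)-4-methoxy-2-[2-(triethylsilyloxy)propan-2-yl]-2,3-dihydro-1-benzofuran-7-yl}prop-2-en-1-one | COc1ccc(C(=O)/C=C/c2ccc(O)cc2)c2c1C[C@H](C(C)(C)O[Si](CC)(CC)CC)O2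
F9 | step 2 | 3-bromo-6-methoxy-2-[(2-methylprop-2-en-1-yl)oxy]benzaldehyde | COc1ccc(Br)c(OCC(C)=C)c1C=O
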